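The route rests on disconnecting the two neighbouring carbon substituents of the central benzoic acid ring (C1 carboxyl, C2 aroyl, C3 hydroxyl): the C4 acetyl group and the C5 carboxymethyl arm, an ortho pair lying beside the C3 oxygen. An aryne spanning C4–C5 inserts into the CH2–C(=O) σ-bond of methyl acetoacetate, so the C5–CH2 and C4–acyl bonds form in one operation while the C3 methoxy group steers the enolate to C5. The aryne precursor is the complete tetra-ortho-substituted benzophenone, methyl 2-(2,6-dimethoxybenzoyl)-3-methoxybenzoate carrying a C4 triflate and a C5 trimethylsilyl group, reached from 5-bromovanillin by retro-Brook silylation and acetal-directed lithiation. One boron tribromide treatment finally unmasks all five acidic groups.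

Key step: step 9

Remark: huanglongmycin D has no stereocentre, stereogenic axis or configured double bond, so the achiral compound itself is the required single stereoisomer and no asymmetric step is needed.

Step 1
Reactants: 1 5-bromovanillin (3-bromo-4-hydroxy-5-methoxybenzaldehyde)
Product: 2 2-bromo-4-(dimethoxymethyl)-6-methoxyphenol
Conditions: HC(OMe)3, MeOH, cat. p-TsOH, rt; then Et3N, concentrate
Reagents that add atoms: trimethyl orthoformate COC(OC)OC; methanol CO
Why: Acid-catalysed acetalisation, driven by the orthoformate as water scavenger, masks the formyl group against n-BuLi and turns it into the ortho director needed in step 3.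

Step 2
Reactants: 2 2-bromo-4-(dimethoxymethyl)-6-methoxyphenol
Product: 5 [5-(dimethoxymethyl)-3-methoxy-2-(methoxymethoxy)phenyl]trimethylsilane, via aryl trimethylsilyl ether 3 (not isolated), via lithium phenoxide 4 (not isolated)
Conditions: HMDS, THF, 70 °C, evaporate; n-BuLi, THF, –78 °C; then MOMCl, –78 °C → rt
Reagents that add atoms: hexamethyldisilazane C[Si](C)(C)N[Si](C)(C)C; chloromethyl methyl ether COCCl
Why: O-Silylation and bromine–lithium exchange set off the 1,3 O→C silyl shift (retro-Brook rearrangement), driven by formation of the lithium phenoxide, which is capped in the same flask by Williamson-type O-alkylation with the reactive chloromethyl ether.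

Step 3
Reactants: 5 [5-(dimethoxymethyl)-3-methoxy-2-(methoxymethoxy)phenyl]trimethylsilane; 6 2,6-dimethoxybenzaldehyde
Product: 8 rac-(2,6-dimethoxyphenyl)[2-(dimethoxymethyl)-6-methoxy-5-(methoxymethoxy)-4-(trimethylsilyl)phenyl]methanol, via aryllithium 7 (not isolated)
Conditions: n-BuLi, TMEDA, Et2O, 0 °C; then 6, THF, –78 °C → rt; then H2O (non-acidic work-up)
Reagents that add atoms: none
Why: Directed ortho-metalation removes the C2 proton flanked by acetal and methoxy group (cooperative coordination) while C6 is shielded by the silyl group, and the aryllithium adds 1,2 to the non-enolisable aldehyde; the carbinol centre forms as a racemate and is erased in step 4.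

Step 4
Reactants: 8 rac-(2,6-dimethoxyphenyl)[2-(dimethoxymethyl)-6-methoxy-5-(methoxymethoxy)-4-(trimethylsilyl)phenyl]methanol
Product: 9 (2,6-dimethoxyphenyl)[2-(dimethoxymethyl)-6-methoxy-5-(methoxymethoxy)-4-(trimethylsilyl)phenyl]methanone
Conditions: Dess–Martin periodinane, pyridine, CH2Cl2, 0 °C → rt
Reagents that add atoms: none
Why: Dess–Martin oxidation should convert the hindered benzhydrol into the diaryl ketone under buffered, non-acidic conditions that leave the acetal, the MOM ether and the aryl–silicon bond untouched.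

Step 5
Reactants: 9 (2,6-dimethoxyphenyl)[2-(dimethoxymethyl)-6-methoxy-5-(methoxymethoxy)-4-(trimethylsilyl)phenyl]methanone
Product: 10 2-(2,6-dimethoxybenzoyl)-4-hydroxy-3-methoxy-5-(trimethylsilyl)benzaldehyde
Conditions: 2 M aq HCl, THF, 40 °C
Reagents that add atoms: water O
Why: Acid-catalysed hydrolysis cleaves both acetal-type groups at once (dimethyl acetal to aldehyde, MOM ether to phenol), while the aryl–silicon bond on the doubly acylated ring should resist protodesilylation in dilute acid.

Step 6
Reactants: 10 2-(2,6-dimethoxybenzoyl)-4-hydroxy-3-methoxy-5-(trimethylsilyl)benzaldehyde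
Product: 11 3-(2,6-dimethoxybenzoyl)-4-formyl-2-methoxy-6-(trimethylsilyl)phenyl trifluoromethanesulfonate
Conditions: Tf2O, pyridine, CH2Cl2, 0 °C
Reagents that add atoms: trifluoromethanesulfonic anhydride O=S(=O)(OS(=O)(=O)C(F)(F)F)C(F)(F)F
Why: O-Sulfonylation of the acidic (para-formyl) phenol with triflic anhydride and an amine base is the standard completion of an o-silylaryl triflate and uses no fluoride or strong base that could trigger it.

Step 7
Reactants: 11 3-(2,6-dimethoxybenzoyl)-4-formyl-2-methoxy-6-(trimethylsilyl)phenyl trifluoromethanesulfonate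
Product: 12 2-(2,6-dimethoxybenzoyl)-3-methoxy-4-(trifluoromethylsulfonyloxy)-5-(trimethylsilyl)benzoic acid
Conditions: NaClO2, NaH2PO4, 2-methyl-2-butene, t-BuOH/THF/H2O, rt
Reagents that add atoms: sodium chlorite [Na+].[O-]Cl=O
Why: Pinnick oxidation is selective for the aldehyde, the alkene scavenges hypochlorous acid, and the mildly acidic buffer should leave the aryl triflate and the C–Si bond of the now electron-poor ring intact.

Step 8
Reactants: 12 2-(2,6-dimethoxybenzoyl)-3-methoxy-4-(trifluoromethylsulfonyloxy)-5-(trimethylsilyl)benzoic acid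
Product: 13 methyl 2-(2,6-dimethoxybenzoyl)-3-methoxy-4-(trifluoromethylsulfonyloxy)-5-(trimethylsilyl)benzoate
Conditions: TMSCHN2, PhMe/MeOH, 0 °C → rt
Reagents that add atoms: trimethylsilyldiazomethane C[Si](C)(C)C=[N+]=[N-]
Why: Esterification by O-alkylation of the carboxylic acid with diazomethane released in situ runs under neutral conditions, should give the open (normal) methyl ester and not the cyclic pseudo-ester, and spares the silyl triflate.

Step 9
Reactants: 13 methyl 2-(2,6-dimethoxybenzoyl)-3-methoxy-4-(trifluoromethylsulfonyloxy)-5-(trimethylsilyl)benzoate; 14 methyl acetoacetate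
Product: 17 methyl 4-acetyl-2-(2,6-dimethoxybenzoyl)-3-methoxy-5-(2-methoxy-2-oxoethyl)benzoate, via aryne 15 (not isolated), via benzocyclobutenoxide 16 (not isolated)
Conditions: CsF (3 equiv), 14 (2 equiv), MeCN, 80 °C
Reagents that add atoms: none
Why: Fluoride attack on silicon expels the neighbouring triflate to give aryne 15; the caesium enolate of 14 adds through carbon to C5, the resulting C4 aryl anion closes onto the ketone carbonyl (4-exo-trig) to give 16, and retro-aldol-type fragmentation of the strained ring leaves the acetyl group on C4 and a stabilised ester enolate on the new C5 methylene, which is then protonated. The closest known reaction type is the aryne acyl-alkylation, the σ-bond insertion of arynes into β-keto esters, which is established for 3-alkoxybenzynes and acetoacetates. No ring is retained and 17 has no stereocentre; the two transient stereocentres of 16 vanish on fragmentation. The step needs regioselective addition to the unsymmetrical aryne, and the inductively withdrawing C3 methoxy group secures it by polarising and distorting the triple bond so that C5 is the electrophilic terminus and charge builds up at C4 next to oxygen. Chemoselectivity is helped by the substrate, since the diaryl ketone has no α-hydrogen and is buried between four ortho substituents and the methyl esters are inert to CsF in acetonitrile. An excess of 14 should suppress a second arylation of the product methylene.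

Step 10
Reactants: 17 methyl 4-acetyl-2-(2,6-dimethoxybenzoyl)-3-methoxy-5-(2-methoxy-2-oxoethyl)benzoate
Product: 18 huanglongmycin D, 4-acetyl-5-(carboxymethyl)-2-(2,6-dihydroxybenzoyl)-3-hydroxybenzoic acid
Conditions: BBr3 (excess), CH2Cl2, –78 °C → rt; then H2O
Reagents that add atoms: none
Why: Boron tribromide dealkylation (bromide attack on the methyl groups of boron-complexed oxygens) should cleave the three aryl methyl ethers, each activated by chelation to an ortho carbonyl, and on warming also the two methyl esters, and aqueous hydrolysis of the boron esters then releases the triphenol diacid without exposing the o-acetyl arylacetate to base.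

Compound list
1 | 5-bromovanillin (3-bromo-4-hydroxy-5-methoxybenzaldehyde) | COc1cc(C=O)cc(Br)c1O | starting material
2 | 2-bromo-4-(dimethoxymethyl)-6-methoxyphenol | COC(OC)c1cc(OC)c(O)c(Br)c1 | intermediate
3 | [2-bromo-4-(dimethoxymethyl)-6-methoxyphenoxy]trimethylsilane (formed in situ) | COC(OC)c1cc(OC)c(O[Si](C)(C)C)c(Br)c1 | intermediate
4 | lithium 4-(dimethoxymethyl)-2-methoxy-6-(trimethylsilyl)phenoxide (formed in situ) | COC(OC)c1cc(OC)c([O-])c([Si](C)(C)C)c1.[Li+] | intermediate
5 | [5-(dimethoxymethyl)-3-methoxy-2-(methoxymethoxy)phenyl]trimethylsilane | COCOc1c(OC)cc(C(OC)OC)cc1[Si](C)(C)C | intermediate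
6 | 2,6-dimethoxybenzaldehyde | COc1cccc(OC)c1C=O | starting material
7 | [2-(dimethoxymethyl)-6-methoxy-5-(methoxymethoxy)-4-(trimethylsilyl)phenyl]lithium (formed in situ) | [Li]c1c(C(OC)OC)cc([Si](C)(C)C)c(OCOC)c1OC | intermediate
8 | rac-(2,6-dimethoxyphenyl)[2-(dimethoxymethyl)-6-methoxy-5-(methoxymethoxy)-4-(trimethylsilyl)phenyl]methanol (racemic carbinol) | COC(OC)c1cc([Si](C)(C)C)c(OCOC)c(OC)c1C(O)c1c(OC)cccc1OC | intermediate
9 | (2,6-dimethoxyphenyl)[2-(dimethoxymethyl)-6-methoxy-5-(methoxymethoxy)-4-(trimethylsilyl)phenyl]methanone | COC(OC)c1cc([Si](C)(C)C)c(OCOC)c(OC)c1C(=O)c1c(OC)cccc1OC | intermediate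
10 | 2-(2,6-dimethoxybenzoyl)-4-hydroxy-3-methoxy-5-(trimethylsilyl)benzaldehyde | O=Cc1cc([Si](C)(C)C)c(O)c(OC)c1C(=O)c1c(OC)cccc1OC | intermediate
11 | 3-(2,6-dimethoxybenzoyl)-4-formyl-2-methoxy-6-(trimethylsilyl)phenyl trifluoromethanesulfonate | O=Cc1cc([Si](C)(C)C)c(OS(=O)(=O)C(F)(F)F)c(OC)c1C(=O)c1c(OC)cccc1OC | intermediate
12 | 2-(2,6-dimethoxybenzoyl)-3-methoxy-4-(trifluoromethylsulfonyloxy)-5-(trimethylsilyl)benzoic acid | OC(=O)c1cc([Si](C)(C)C)c(OS(=O)(=O)C(F)(F)F)c(OC)c1C(=O)c1c(OC)cccc1OC | intermediate
13 | methyl 2-(2,6-dimethoxybenzoyl)-3-methoxy-4-(trifluoromethylsulfonyloxy)-5-(trimethylsilyl)benzoate | COC(=O)c1cc([Si](C)(C)C)c(OS(=O)(=O)C(F)(F)F)c(OC)c1C(=O)c1c(OC)cccc1OC | intermediate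
14 | methyl acetoacetate | CC(=O)CC(=O)OC | starting material
15 | methyl 2-(2,6-dimethoxybenzoyl)-3-methoxy-4,5-didehydrobenzoate (aryne, formed in situ) | COC(=O)C1=CC#CC(OC)=C1C(=O)c1c(OC)cccc1OC | intermediate
16 | caesium 3-(2,6-dimethoxybenzoyl)-2-methoxy-4,7-bis(methoxycarbonyl)-8-methylbicyclo[4.2.0]octa-1,3,5-trien-8-olate (formed in situ, mixture of stereoisomers) | COC(=O)C1c2cc(C(=O)OC)c(C(=O)c3c(OC)cccc3OC)c(OC)c2C1(C)[O-].[Cs+] | intermediate
17 | methyl 4-acetyl-2-(2,6-dimethoxybenzoyl)-3-methoxy-5-(2-methoxy-2-oxoethyl)benzoate | COC(=O)Cc1cc(C(=O)OC)c(C(=O)c2c(OC)cccc2OC)c(OC)c1C(C)=O | intermediate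
18 | huanglongmycin D, 4-acetyl-5-(carboxymethyl)-2-(2,6-dihydroxybenzoyl)-3-hydroxybenzoic acid (achiral) | CC(=O)c1c(CC(=O)O)cc(C(=O)O)c(C(=O)c2c(O)cccc2O)c1O | target

Total step count: 10. Longest linear sequence: 10 steps (1 → 18); 6 and 14 enter as purchased reagents.

Steps most likely to fail

Step 9. The C4 aryl anion may be protonated before it closes onto the ketone, which would stop the sequence at plain α-arylation. The enolate may also add through oxygen, or the product methylene may be arylated a second time. The fallback avoids the aryne and builds the two arms by cross-coupling; it sets out from 10 and returns at 17. NIS in MeCN should replace the silyl group of phenol 10 by iodine (ipso-iododesilylation directed by the ortho hydroxyl) to give 2-(2,6-dimethoxybenzoyl)-4-hydroxy-5-iodo-3-methoxybenzaldehyde F1. Triflation, Pinnick oxidation and methylation with TMSCHN2, run as in steps 6–8, should then give in turn 3-(2,6-dimethoxybenzoyl)-4-formyl-6-iodo-2-methoxyphenyl trifluoromethanesulfonate F2, 2-(2,6-dimethoxybenzoyl)-5-iodo-3-methoxy-4-(trifluoromethylsulfonyloxy)benzoic acid F3 and methyl 2-(2,6-dimethoxybenzoyl)-5-iodo-3-methoxy-4-(trifluoromethylsulfonyloxy)benzoate F4. The C5 iodide, more reactive than the doubly flanked C4 triflate, would undergo Negishi coupling (Pd2(dba)3, XPhos, THF) with the Reformatsky reagent bromo(2-methoxy-2-oxoethyl)zinc F5, made from methyl bromoacetate and zinc, to give methyl 2-(2,6-dimethoxybenzoyl)-3-methoxy-5-(2-methoxy-2-oxoethyl)-4-(trifluoromethylsulfonyloxy)benzoate F6. Stille coupling of the C4 triflate with tributyl(1-ethoxyvinyl)stannane (Pd(PPh3)4, LiCl, dioxane, 100 °C) would give the enol ether methyl 2-(2,6-dimethoxybenzoyl)-4-(1-ethoxyethenyl)-3-methoxy-5-(2-methoxy-2-oxoethyl)benzoate F7, which dilute HCl hydrolyses to 17.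

Step 3. Bond formation between an aryllithium flanked on both sides and an aldehyde flanked on both sides may be slow, so that the anion is lost by proton return before it adds. The fallback reverses the roles of the two rings; it sets out from 5 and returns at 8. Aryllithium 7, generated from 5 as before, is trapped with the small electrophile DMF to give 6-(dimethoxymethyl)-2-methoxy-3-(methoxymethoxy)-4-(trimethylsilyl)benzaldehyde F8. The stable nucleophile 2,6-dimethoxyphenyllithium F9, made from 1,3-dimethoxybenzene and n-BuLi and usable in excess and at higher temperature, is then added to F8 to give carbinol 8.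

Step 10. Dealkylation of the two methyl esters may stay incomplete, or the long exposure to the Lewis acid at room temperature may cause condensation of the acetyl and acetic acid arms. The fallback separates ester and ether cleavage; it sets out from 17 and returns at 18. Saponification with LiOH in aqueous THF at 0 °C, where hydrolysis of the unhindered esters should outrun enolate condensation, would give 4-acetyl-5-(carboxymethyl)-2-(2,6-dimethoxybenzoyl)-3-methoxybenzoic acid F10. A short treatment with BBr3 at –78 → 0 °C, needing only the chelation-assisted ether cleavages, then gives 18.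

Further compounds
F1 | step 9 | 2-(2,6-dimethoxybenzoyl)-4-hydroxy-5-iodo-3-methoxybenzaldehyde | O=Cc1cc(I)c(O)c(OC)c1C(=O)c1c(OC)cccc1OC
F2 | step 9 | 3-(2,6-dimethoxybenzoyl)-4-formyl-6-iodo-2-methoxyphenyl trifluoromethanesulfonate | O=Cc1cc(I)c(OS(=O)(=O)C(F)(F)F)c(OC)c1C(=O)c1c(OC)cccc1OC
F3 | step 9 | 2-(2,6-dimethoxybenzoyl)-5-iodo-3-methoxy-4-(trifluoromethylsulfonyloxy)benzoic acid | OC(=O)c1cc(I)c(OS(=O)(=O)C(F)(F)F)c(OC)c1C(=O)c1c(OC)cccc1OC
F4 | step 9 | methyl 2-(2,6-dimethoxybenzoyl)-5-iodo-3-methoxy-4-(trifluoromethylsulfonyloxy)benzoate | COC(=O)c1cc(I)c(OS(=O)(=O)C(F)(F)F)c(OC)c1C(=O)c1c(OC)cccc1OC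
F5 | step 9 | bromo(2-methoxy-2-oxoethyl)zinc | COC(=O)C[Zn]Br
F6 | step 9 | methyl 2-(2,6-dimethoxybenzoyl)-3-methoxy-5-(2-methoxy-2-oxoethyl)-4-(trifluoromethylsulfonyloxy)benzoate | COC(=O)Cc1cc(C(=O)OC)c(C(=O)c2c(OC)cccc2OC)c(OC)c1OS(=O)(=O)C(F)(F)F
F7 | step 9 | methyl 2-(2,6-dimethoxybenzoyl)-4-(1-ethoxyethenyl)-3-methoxy-5-(2-methoxy-2-oxoethyl)benzoate | CCOC(=C)c1c(CC(=O)OC)cc(C(=O)OC)c(C(=O)c2c(OC)cccc2OC)c1OC
F8 | step 3 | 6-(dimethoxymethyl)-2-methoxy-3-(methoxymethoxy)-4-(trimethylsilyl)benzaldehyde | COC(OC)c1cc([Si](C)(C)C)c(OCOC)c(OC)c1C=O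
F9 | step 3 | 2,6-dimethoxyphenyllithium | [Li]c1c(OC)cccc1OC
F10 | step 10 | 4-acetyl-5-(carboxymethyl)-2-(2,6-dimethoxybenzoyl)-3-methoxybenzoic acid | CC(=O)c1c(CC(=O)O)cc(C(=O)O)c(C(=O)c2c(OC)cccc2OC)c1OC
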